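## The problem

The target 25 is a trimer of 7-oxygenated coumarins and has no stereocentre. Coumarin A (7-hydroxy) is bonded through C8 to C6 of coumarin B, and the C7 oxygen of B is an ether bridge to C3 of coumarin C (7-hydroxy). The A–B bond is the difficult one: C8 of A lies between the oxygen-bearing carbons C7 and C8a, and C6 of B has the aryloxy group on the neighbouring C7, so the biaryl is tri-ortho-substituted and a cross-coupling would need a hindered 2,6-dioxygenated aryl metal that loses its metal easily. The second link, an aryl ether at the enol-like C3 of a 2-pyranone, is not open to ordinary nucleophilic aromatic substitution and is best made while the pyranone of C is closed around it. The fragile parts are the three lactones, which open with hydroxide, alkoxide and amide bases, and the three electron-poor C3=C4 bonds, which take up hydrogen and nucleophiles and dimerise in ultraviolet light; the two phenols must therefore be masked by groups that come off without base, hydrogen or light. The two oxygens of ring A must also be told apart, because the one on C8a becomes the lactone oxygen and the one on C7 ends as a free phenol. The enabling feature is that C8 of A, aryl-substituted and flanked by oxygenated C7 and C8a, is the pattern produced when aryl alkoxyalkyne 13 is inserted between the carbonyl and alpha carbons of cyclobutenone 16: the alkyne carbons become C8 and C7, the ketone carbon becomes C8a, and the other three ring carbons become C4a, C5 and C6. The crowded biaryl bond then starts as an unhindered aryl–alkyne bond, and the ring A oxygens emerge differentiated as free phenol and methyl ether.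

## Retrosynthesis

Target 25 is traced to its dimethyl ether 24 by cutting the two O–CH3 bonds. Methyl is dictated on ring A by the ynol ether of the key step: a methyl ynol ether has no beta hydrogen and cannot fragment thermally to a ketene, as ethyl and tert-butyl ynol ethers do. Ring C carries the same group so that one Lewis-acid operation frees both phenols. Benzyl ethers are excluded by the three pyranone double bonds, and acyl groups would not survive the organometallic step. The forward reaction must cleave a hindered aryl methyl ether without touching the diaryl-type ether or the lactones.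

The pyranone of A in 24 is opened at C3=C4 and O1–C2 (olefination and lactonisation through cinnamate 23), which leads to salicylaldehyde 22. Removal of the formyl carbon (C4–C4a) leads to phenol 21. Acid-mediated one-step pyranone syntheses were set aside as too harsh for the ether-linked dicoumarin. In 21 only one position ortho to the hydroxyl is free, and it is also para to the methoxy group, so a chelation-directed formylation has a single site to choose. Phenol 21 is simpler than 24 by one ring and already holds the full biaryl.

The benzene ring of A in 21 is then taken apart at C8–C8a and C6–C7, which gives alkyne 13 and cyclobutenone 16. The neighbouring cut, the A–B biaryl bond itself, would require coupling a 2,6-dioxygenated aryl metal to an ortho-substituted halide. The chosen cut replaces that with an unhindered aryl–alkyne bond and a four-carbon ketone, and delivers the two oxygens of ring A already differentiated. The forward reaction needs a regiospecific ketene–alkyne cycloaddition and lactones that tolerate neutral heating; both are reasonable.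

Alkyne 13 is cut at the C6(B)–C(sp) bond to give iodide 9 and the two-carbon methoxyalkyne unit, which comes from acetal 10 through lithium acetylide 11 and zinc acetylide 12. A zinc acetylide is preferred over copper/amine alkynylation, which is poorly behaved with alkoxyalkynes, and over lithium or magnesium acetylides, which would add to the lactones.

Iodide 9 is opened at C3=C4 and O1–C2 of coumarin C to give aryloxyacetic acid 6 and salicylaldehyde 7, by a Perkin-type condensation through ester 8. The ether oxygen is already attached to the methylene that becomes C3, so the awkward C3–O bond never has to be made on a pyranone. The alternative, O-arylation of a 3-halocoumarin, has no reliable basis. Aldehyde 7 brings the ring C oxygen as its methyl ether.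

Acid 6 is traced through tert-butyl ester 5 to phenol 4 by cutting the O–CH2 bond. The acid-labile ester spares the lactone from saponification.

Phenol 4 is opened at its pyranone (through cinnamate 3) to give iodo aldehyde 2, and the C–I bond is cut to reach 2,4-dihydroxybenzaldehyde 1. Iodination is placed at the aldehyde stage because C5 of 1 (para to one hydroxyl, ortho to the other) is the favoured site there, whereas the finished 7-hydroxycoumarin would be attacked mainly at C8. An iodide rather than a bromide is carried so that the later coupling runs near room temperature.

Cyclobutenone 16 is traced by dehydrobromination to bromo ketone 15, and 15 by bromodecarboxylation to the commercial acid 14.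

## Roads not taken

Alternative 1: The cut goes through ring A at C5–C6 and C7–C8. In the forward sense the electron-poor pyranone A2 (methyl 3-[2-(benzyloxy)-4-methoxyphenyl]-4-methoxy-2-oxo-2H-pyran-5-carboxylate) would take up ketene acetal A3 (1,1-dimethoxyethene) in a Diels–Alder reaction of inverse electron demand. Decarboxylative cycloreversion of the bridged adduct and loss of one acetal methoxy group would leave benzoate A1 (methyl 3-[2-(benzyloxy)-4-methoxyphenyl]-2,4-dimethoxybenzoate).
- Merits: the reagents are stable, no strained volatile ketone or acid-sensitive ynol ether is needed, the biaryl bond is already present in A2, and the risky cycloaddition comes early on cheap material. In these respects it is the safer road.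
- Weak points: A1 holds both ring A oxygens and the future O1 of ring B as methyl ethers that must later be told apart. Its ester must be brought to the aldehyde level before the pyranone of A can close. The pyranone of B and all of ring C are still missing. A2 itself needs a multistep preparation, and its 4-methoxy group lowers its reactivity as a diene.
- Comparison: the chosen plan accepts a late and less certain key step, and sets against it a convergent route in which rings B and C are complete before ring A is built, the ring A oxygens come out differentiated, and only three steps follow.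

Alternative 2: The cut goes through ring B at C5–C6 and C4a–C8a. The bis(silyloxy)diene A5 (4-(2,6-dimethoxyphenyl)-1-methoxy-1,3-bis(trimethylsilyloxy)buta-1,3-diene) would add to propiolate A6 (methyl propiolate) and aromatise by loss of the acetal alkoxy group, giving resorcinol ester A4 (methyl 5-(2,6-dimethoxyphenyl)-2,4-dihydroxybenzoate).
- Merits: the biaryl bond comes from an arylacetic acid derivative without any coupling, and the regiochemistry of such cycloadditions is dependable. The two phenols of ring B in A4 are differentiated, since the one beside the ester is hydrogen-bonded, so the ether to ring C could be started selectively. On that last point it is better than a route that must rely on order of events.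
- Weak points: the nucleophilic diene terminus carries the bulky 2,6-dimethoxyphenyl group, which should slow the cycloaddition. Ring A arrives as a symmetric dimethoxyphenyl that must be desymmetrised by mono-demethylation in the presence of other methyl ethers. All three pyranones remain to be closed after the key step.
- Comparison: the chosen plan needs one pyranone closure after its key step, and desymmetrisation of ring A is built into the benzannulation.

Alternative 3: The cut opens ring C at C3=C4 and O1–C2 as the last ring-forming event. Aryloxyacetic acid A8 (2-{[6-(7-hydroxy-2-oxo-2H-chromen-8-yl)-2-oxo-2H-chromen-7-yl]oxy}acetic acid) and aldehyde 1 would condense under classical anhydride Perkin conditions to the diacetate A7 of the target, which needs only mild solvolysis.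
- Merits: the end game is gentler than a Lewis-acid demethylation, and ring C does not have to ride through organometallic and thermal steps. The closure is sound; the chosen route uses the same reaction for ring C at step 5.
- Weak points: as the central idea it leaves the real difficulty, the tri-ortho-substituted A–B biaryl inside A8, unsolved. A8 would have to come from a hindered coupling of two coumarin halves or from a ring A construction like the one chosen here.
- Comparison: the chosen plan keeps the Perkin closure but runs it early on the simple acid 6, and adds a concrete answer to the biaryl problem. Its cost is the harsher final deprotection.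

Key step: step 9

Assumption: the target structure defines no stereochemical element, so the hindered A–B biaryl axis is treated as configurationally undefined and no control over it is attempted.

## Route

Step 1
Reactants: 1 2,4-dihydroxybenzaldehyde
Product: 2 2,4-dihydroxy-5-iodobenzaldehyde
Conditions: ICl, AcOH, rt; recrystallisation
Reagents that add atoms: iodine monochloride, ClI
Why: Electrophilic aromatic iodination; C5 is para to the 2-hydroxyl and ortho to the 4-hydroxyl and less hindered than C3 between the two hydroxyls, so the 5-iodo isomer should predominate and should be separable from the 3-iodo isomer by crystallisation.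

Step 2
Reactants: 2 2,4-dihydroxy-5-iodobenzaldehyde
Product: 4 7-hydroxy-6-iodo-2H-chromen-2-one, via iodinated E-cinnamate ester 3 (not isolated)
Conditions: Ph3P=CHCO2Et, PhNEt2, reflux
Reagents that add atoms: ethyl (triphenylphosphoranylidene)acetate, CCOC(=O)C=P(c1ccccc1)(c1ccccc1)c1ccccc1
Why: Wittig olefination to cinnamate 3, then thermal E-to-Z isomerisation and lactonisation in the high-boiling amine, the standard one-pot coumarin synthesis from salicylaldehydes; the aryl iodide is a spectator.

Step 3
Reactants: 4 7-hydroxy-6-iodo-2H-chromen-2-one
Product: 5 tert-butyl 2-[(6-iodo-2-oxo-2H-chromen-7-yl)oxy]acetate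
Conditions: BrCH2CO2t-Bu, K2CO3, DMF, rt
Reagents that add atoms: tert-butyl bromoacetate, CC(C)(C)OC(=O)CBr
Why: Williamson ether synthesis on the only phenol; carbonate in DMF at room temperature should not open the lactone.

Step 4
Reactants: 5 tert-butyl 2-[(6-iodo-2-oxo-2H-chromen-7-yl)oxy]acetate
Product: 6 2-[(6-iodo-2-oxo-2H-chromen-7-yl)oxy]acetic acid
Conditions: TFA, CH2Cl2, rt
Reagents that add atoms: none
Why: Acidolysis of the tert-butyl ester frees the acid without hydroxide, so the lactone is never opened.

Step 5
Reactants: 6 2-[(6-iodo-2-oxo-2H-chromen-7-yl)oxy]acetic acid; 7 2-hydroxy-4-methoxybenzaldehyde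
Product: 9 6-iodo-7-[(7-methoxy-2-oxo-2H-chromen-3-yl)oxy]-2H-chromen-2-one, via O-acylated salicylaldehyde 8 (not isolated)
Conditions: Ac2O, Et3N, 120 °C
Reagents that add atoms: none
Why: Perkin–Oglialoro condensation, the established route from aryloxyacetic acids and salicylaldehydes to 3-aryloxycoumarins; the acid is activated as a mixed anhydride, the phenol of 7 is expected to be acylated to 8, and intramolecular aldol condensation of the activated methylene onto the aldehyde followed by dehydration closes the pyranone of C.

Step 6
Reactants: 9 6-iodo-7-[(7-methoxy-2-oxo-2H-chromen-3-yl)oxy]-2H-chromen-2-one; 10 chloroacetaldehyde dimethyl acetal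
Product: 13 6-(methoxyethynyl)-7-[(7-methoxy-2-oxo-2H-chromen-3-yl)oxy]-2H-chromen-2-one, via lithium methoxyacetylide 11 (not isolated), via methoxyethynylzinc chloride 12 (not isolated)
Conditions: n-BuLi, Et2NH, THF, 0 °C (LiNEt2, 3 equiv); 10, 0 °C to rt; ZnCl2 (excess), THF, 0 °C; then 9, Pd(PPh3)4 (cat.), THF, rt to 40 °C; chromatography on Et3N-deactivated silica
Reagents that add atoms: none
Why: Two eliminations and a deprotonation convert 10 into 11 (a known in situ preparation), transmetalation gives 12, and Negishi coupling of alkoxyethynylzinc chlorides with aryl iodides through oxidative addition to zerovalent palladium is established; the zinc acetylide is not nucleophilic enough to attack the lactones, and excess ZnCl2 removes any residual lithium amide before 9 is added.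

Step 7
Reactants: 14 3-oxocyclobutane-1-carboxylic acid
Product: 15 3-bromocyclobutan-1-one
Conditions: HgO, Br2, MgSO4, CH2Cl2, reflux
Reagents that add atoms: bromine, BrBr
Why: Cristol–Firth variant of the Hunsdiecker bromodecarboxylation, the known preparation of this bromo ketone.

Step 8
Reactants: 15 3-bromocyclobutan-1-one
Product: 16 cyclobut-2-en-1-one
Conditions: n-Bu3N, neat, rt, reduced pressure; product distilled into a −78 °C trap and kept as a cold toluene solution
Reagents that add atoms: none
Why: Base-induced beta-elimination (E1cB) of the beta-bromo ketone; the high-boiling amine lets the volatile, polymerisation-prone enone distil out as it forms, as in the known preparation.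

Step 9
Reactants: 13 6-(methoxyethynyl)-7-[(7-methoxy-2-oxo-2H-chromen-3-yl)oxy]-2H-chromen-2-one; 16 cyclobut-2-en-1-one
Product: 21 6-(2-hydroxy-6-methoxyphenyl)-7-[(7-methoxy-2-oxo-2H-chromen-3-yl)oxy]-2H-chromen-2-one, via vinylketene 17 (not isolated), via vinylcyclobutenone adduct 18 (not isolated), via dienylketene 19 (not isolated), via cyclohexadienone tautomer 20 (not isolated)
Conditions: 16 (excess, added in portions as a toluene solution), toluene, sealed tube, 80 °C then 110 °C
Reagents that add atoms: none
Why: Danheiser benzannulation, the closest known reaction type being the thermal annulation of cyclobutenones with 1-alkoxy- and 1-siloxyalkynes to resorcinol monoethers. On heating, 16 opens in a four-electron electrocyclic step to vinylketene 17. The aryl-bearing carbon of the ynol ether is the nucleophilic one, so it bonds to the ketene carbonyl carbon while the methoxy-bearing carbon bonds to the ketene alpha carbon, a regiospecific [2+2] cycloaddition that gives 18 and forms C8–C8a and C6–C7 of ring A. Adduct 18 reopens by a second four-electron electrocyclic cleavage to dienylketene 19, whose ketene carbon and vinyl terminus close the six-membered benzene ring of A in a thermally allowed disrotatory six-electron electrocyclisation to 20, which tautomerises to the phenol. No stereocentre is set, since the only sp3 ring carbon of 18 is lost on ring opening. The selectivity needed is regiochemical and rests on the polarity of the ynol ether, which places the aryl group between the new hydroxyl and the methoxy group; chemoselectivity follows because the electrophilic ketene ignores the electron-poor C3=C4 bonds of rings B and C. The methyl ynol ether has no beta hydrogen and cannot fragment to an arylketene at these temperatures, and the lactones are inert to neutral heating.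

Step 10
Reactants: 21 6-(2-hydroxy-6-methoxyphenyl)-7-[(7-methoxy-2-oxo-2H-chromen-3-yl)oxy]-2H-chromen-2-one
Product: 22 2-hydroxy-4-methoxy-3-{7-[(7-methoxy-2-oxo-2H-chromen-3-yl)oxy]-2-oxo-2H-chromen-6-yl}benzaldehyde
Conditions: MgCl2, Et3N, (CH2O)n, MeCN, reflux; dilute HCl work-up
Reagents that add atoms: paraformaldehyde (as formaldehyde), C=O
Why: Casnati–Skattebøl ortho-formylation; the magnesium phenoxide delivers formaldehyde to the only free ortho position, which is also para to the methoxy group, and a second formaldehyde oxidises the benzylic alkoxide to the aldehyde; 2-arylphenols are known substrates and the mild amine base should leave the lactones intact.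

Step 11
Reactants: 22 2-hydroxy-4-methoxy-3-{7-[(7-methoxy-2-oxo-2H-chromen-3-yl)oxy]-2-oxo-2H-chromen-6-yl}benzaldehyde
Product: 24 7-methoxy-8-{7-[(7-methoxy-2-oxo-2H-chromen-3-yl)oxy]-2-oxo-2H-chromen-6-yl}-2H-chromen-2-one, via E-cinnamate ester 23 (not isolated)
Conditions: Ph3P=CHCO2Et, PhNEt2, reflux
Reagents that add atoms: ethyl (triphenylphosphoranylidene)acetate, CCOC(=O)C=P(c1ccccc1)(c1ccccc1)c1ccccc1
Why: Wittig olefination followed by thermal isomerisation and lactonisation, as in step 2; the aldehyde is unhindered and the existing coumarins and methyl ethers are thermally robust.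

Step 12
Reactants: 24 7-methoxy-8-{7-[(7-methoxy-2-oxo-2H-chromen-3-yl)oxy]-2-oxo-2H-chromen-6-yl}-2H-chromen-2-one
Product: 25 7-hydroxy-8-{7-[(7-hydroxy-2-oxo-2H-chromen-3-yl)oxy]-2-oxo-2H-chromen-6-yl}-2H-chromen-2-one
Conditions: BBr3 (excess), CH2Cl2, −78 °C to rt; then ice-water
Reagents that add atoms: none
Why: Lewis-acid cleavage of aryl methyl ethers by bromide attack at the methyl carbon, routine for methoxycoumarins; the ether between rings B and C has only sp2 carbons on oxygen and cannot be cleaved this way, and the lactones merely coordinate the reagent, which is why an excess is used.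

## Compound list

1 | 2,4-dihydroxybenzaldehyde | O=Cc1ccc(O)cc1O | starting material
2 | 2,4-dihydroxy-5-iodobenzaldehyde | O=Cc1cc(I)c(O)cc1O | intermediate
3 | ethyl (2E)-3-(2,4-dihydroxy-5-iodophenyl)prop-2-enoate | CCOC(=O)/C=C/c1cc(I)c(O)cc1O | intermediate (not isolated)
4 | 7-hydroxy-6-iodo-2H-chromen-2-one | O=c1ccc2cc(I)c(O)cc2o1 | intermediate
5 | tert-butyl 2-[(6-iodo-2-oxo-2H-chromen-7-yl)oxy]acetate | CC(C)(C)OC(=O)COc1cc2oc(=O)ccc2cc1I | intermediate
6 | 2-[(6-iodo-2-oxo-2H-chromen-7-yl)oxy]acetic acid | OC(=O)COc1cc2oc(=O)ccc2cc1I | intermediate
7 | 2-hydroxy-4-methoxybenzaldehyde | COc1ccc(C=O)c(O)c1 | starting material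
8 | 2-formyl-5-methoxyphenyl 2-[(6-iodo-2-oxo-2H-chromen-7-yl)oxy]acetate | COc1ccc(C=O)c(OC(=O)COc2cc3oc(=O)ccc3cc2I)c1 | intermediate (not isolated)
9 | 6-iodo-7-[(7-methoxy-2-oxo-2H-chromen-3-yl)oxy]-2H-chromen-2-one | COc1ccc2cc(Oc3cc4oc(=O)ccc4cc3I)c(=O)oc2c1 | intermediate
10 | chloroacetaldehyde dimethyl acetal (2-chloro-1,1-dimethoxyethane) | ClCC(OC)OC | starting material
11 | lithium methoxyacetylide | [Li]C#COC | intermediate (not isolated)
12 | methoxyethynylzinc chloride | Cl[Zn]C#COC | intermediate (not isolated)
13 | 6-(methoxyethynyl)-7-[(7-methoxy-2-oxo-2H-chromen-3-yl)oxy]-2H-chromen-2-one | COC#Cc1cc2ccc(=O)oc2cc1Oc1cc2ccc(OC)cc2oc1=O | intermediate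
14 | 3-oxocyclobutane-1-carboxylic acid | O=C1CC(C(=O)O)C1 | starting material
15 | 3-bromocyclobutan-1-one | O=C1CC(Br)C1 | intermediate
16 | cyclobut-2-en-1-one | O=C1C=CC1 | intermediate
17 | buta-1,3-dien-1-one (vinylketene) | C=CC=C=O | intermediate (not isolated)
18 | 6-(2-methoxy-4-oxo-3-vinylcyclobut-1-en-1-yl)-7-[(7-methoxy-2-oxo-2H-chromen-3-yl)oxy]-2H-chromen-2-one, racemic | C=CC1C(OC)=C(C1=O)c1cc2ccc(=O)oc2cc1Oc1cc2ccc(OC)cc2oc1=O | intermediate (not isolated)
19 | (3E)-3-methoxy-2-{7-[(7-methoxy-2-oxo-2H-chromen-3-yl)oxy]-2-oxo-2H-chromen-6-yl}hexa-1,3,5-trien-1-one | O=C=C(/C(OC)=C\C=C)c1cc2ccc(=O)oc2cc1Oc1cc2ccc(OC)cc2oc1=O | intermediate (not isolated)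
20 | 6-(2-methoxy-6-oxocyclohexa-1,3-dien-1-yl)-7-[(7-methoxy-2-oxo-2H-chromen-3-yl)oxy]-2H-chromen-2-one | COC1=C(C(=O)CC=C1)c1cc2ccc(=O)oc2cc1Oc1cc2ccc(OC)cc2oc1=O | intermediate (not isolated)
21 | 6-(2-hydroxy-6-methoxyphenyl)-7-[(7-methoxy-2-oxo-2H-chromen-3-yl)oxy]-2H-chromen-2-one | COc1cccc(O)c1-c1cc2ccc(=O)oc2cc1Oc1cc2ccc(OC)cc2oc1=O | intermediate
22 | 2-hydroxy-4-methoxy-3-{7-[(7-methoxy-2-oxo-2H-chromen-3-yl)oxy]-2-oxo-2H-chromen-6-yl}benzaldehyde | COc1ccc(C=O)c(O)c1-c1cc2ccc(=O)oc2cc1Oc1cc2ccc(OC)cc2oc1=O | intermediate
23 | ethyl (2E)-3-(2-hydroxy-4-methoxy-3-{7-[(7-methoxy-2-oxo-2H-chromen-3-yl)oxy]-2-oxo-2H-chromen-6-yl}phenyl)prop-2-enoate | CCOC(=O)/C=C/c1ccc(OC)c(-c2cc3ccc(=O)oc3cc2Oc2cc3ccc(OC)cc3oc2=O)c1O | intermediate (not isolated)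
24 | 7-methoxy-8-{7-[(7-methoxy-2-oxo-2H-chromen-3-yl)oxy]-2-oxo-2H-chromen-6-yl}-2H-chromen-2-one | COc1ccc2ccc(=O)oc2c1-c1cc2ccc(=O)oc2cc1Oc1cc2ccc(OC)cc2oc1=O | intermediate
25 | 7-hydroxy-8-{7-[(7-hydroxy-2-oxo-2H-chromen-3-yl)oxy]-2-oxo-2H-chromen-6-yl}-2H-chromen-2-one | O=c1ccc2cc(-c3c(O)ccc4ccc(=O)oc34)c(Oc3cc4ccc(O)cc4oc3=O)cc2o1 | target

## Step count and risks

Total: 12 steps. Longest linear sequence: 10 steps (steps 1 to 6 and 9 to 12, from 1). The two-step branch to 16 (steps 7 and 8) joins at step 9.

Step 9 (key step). The most likely failure is that self-condensation and polymerisation of 16 and of vinylketene 17 outrun capture by the aryl-conjugated ynol ether, which is less nucleophilic than the alkyl-substituted alkynes usually used. Acylation of the hindered product phenol by excess 17 and acid-catalysed hydration of the ynol ether by adventitious moisture would lower the return further. A photochemical ketene source is not an option, because the coumarins dimerise under irradiation. The fallback gives up the ring construction and makes the biaryl bond directly; it sets out from iodide 9 and returns at phenol 21. 3-Methoxyphenol F1 is protected (MOMCl, i-Pr2NEt) as 1-methoxy-3-(methoxymethoxy)benzene F2. F2 is lithiated between its two oxygens (n-BuLi, THF, 0 °C) and quenched with B(OMe)3 to give [2-methoxy-6-(methoxymethoxy)phenyl]boronic acid F3. Suzuki–Miyaura coupling of F3 with 9 (Pd(OAc)2, SPhos, anhydrous K3PO4, toluene, 90 °C) should give 6-[2-methoxy-6-(methoxymethoxy)phenyl]-7-[(7-methoxy-2-oxo-2H-chromen-3-yl)oxy]-2H-chromen-2-one F4. Removal of the acetal with HCl in methanol/THF then gives 21. The price is a hindered tri-ortho coupling with a boronic acid prone to protodeboronation, which is why this is the reserve and not the plan.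

Step 6. The ynol ether may be lost through hydration to the arylacetate during work-up and chromatography, and the lithium amide and amine in the one-pot reagent solution may open or add to the lactones if transmetalation to zinc is incomplete. The fallback separates reagent preparation from coupling; it sets out from 9 and 10 and returns at 13. Acetylide 11, made from 10 as before, is quenched with Bu3SnCl and the product is distilled to give tributyl(methoxyethynyl)stannane F5. Stille coupling of F5 with 9 (Pd(PPh3)4, toluene, 80 °C) then runs under neutral, amine-free and salt-free conditions.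

Step 10. Formylation may stall because the ortho biaryl shields the magnesium phenoxide, substitution may occur para to the hydroxyl, and long heating with amine may start to open lactones. The fallback skips the aldehyde and builds the pyranone directly; it sets out from 21 and returns at 24 and needs no new intermediate. Palladium-catalysed hydroarylation of ethyl propiolate by the phenol (Pd(OAc)2, TFA, CH2Cl2, rt), a known coumarin synthesis for electron-rich phenols, should attack the same carbon (ortho to the hydroxyl, para to the methoxy group) and lactonise in the same flask.

Step 5. The anhydride medium may divert aldehyde 7 into condensation with the acetyl group instead of the aryloxyacetyl group, and conversion of the acid may be incomplete. The fallback runs the two events separately without any acetyl source; it sets out from 6 and 7 and returns at 9. Acid 6 is converted with (COCl)2 and catalytic DMF into 2-[(6-iodo-2-oxo-2H-chromen-7-yl)oxy]acetyl chloride F6. F6 acylates the phenol of 7 (Et3N, CH2Cl2, 0 °C) to give ester 8, now isolated, and DBU in MeCN closes the pyranone by intramolecular aldol condensation to 9.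

## Further compounds

F1 | step 9 | 3-methoxyphenol (purchased) | COc1cccc(O)c1
F2 | step 9 | 1-methoxy-3-(methoxymethoxy)benzene | COCOc1cccc(OC)c1
F3 | step 9 | [2-methoxy-6-(methoxymethoxy)phenyl]boronic acid | COCOc1cccc(OC)c1B(O)O
F4 | step 9 | 6-[2-methoxy-6-(methoxymethoxy)phenyl]-7-[(7-methoxy-2-oxo-2H-chromen-3-yl)oxy]-2H-chromen-2-one | COCOc1cccc(OC)c1-c1cc2ccc(=O)oc2cc1Oc1cc2ccc(OC)cc2oc1=O
F5 | step 6 | tributyl(methoxyethynyl)stannane | CCCC[Sn](CCCC)(CCCC)C#COC
F0 | step 10 | none | none
F6 | step 5 | 2-[(6-iodo-2-oxo-2H-chromen-7-yl)oxy]acetyl chloride | O=C(Cl)COc1cc2oc(=O)ccc2cc1I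
A1 | alternative 1 | methyl 3-[2-(benzyloxy)-4-methoxyphenyl]-2,4-dimethoxybenzoate | COC(=O)c1ccc(OC)c(-c2ccc(OC)cc2OCc2ccccc2)c1OC
A2 | alternative 1 | methyl 3-[2-(benzyloxy)-4-methoxyphenyl]-4-methoxy-2-oxo-2H-pyran-5-carboxylate | COC(=O)c1coc(=O)c(-c2ccc(OC)cc2OCc2ccccc2)c1OC
A3 | alternative 1 | 1,1-dimethoxyethene | C=C(OC)OC
A4 | alternative 2 | methyl 5-(2,6-dimethoxyphenyl)-2,4-dihydroxybenzoate | COC(=O)c1cc(-c2c(OC)cccc2OC)c(O)cc1O
A5 | alternative 2 | 4-(2,6-dimethoxyphenyl)-1-methoxy-1,3-bis(trimethylsilyloxy)buta-1,3-diene | COC(O[Si](C)(C)C)=CC(O[Si](C)(C)C)=Cc1c(OC)cccc1OC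
A6 | alternative 2 | methyl propiolate | C#CC(=O)OC
A7 | alternative 3 | 8-{7-[(7-acetoxy-2-oxo-2H-chromen-3-yl)oxy]-2-oxo-2H-chromen-6-yl}-2-oxo-2H-chromen-7-yl acetate | CC(=O)Oc1ccc2cc(Oc3cc4oc(=O)ccc4cc3-c3c(OC(C)=O)ccc4ccc(=O)oc34)c(=O)oc2c1
A8 | alternative 3 | 2-{[6-(7-hydroxy-2-oxo-2H-chromen-8-yl)-2-oxo-2H-chromen-7-yl]oxy}acetic acid | OC(=O)COc1cc2oc(=O)ccc2cc1-c1c(O)ccc2ccc(=O)oc12
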